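**Direct plan and its weak points**

A direct plan would take the chalcone route: ketone A1 (2-hydroxy-3,4,5,6-tetramethoxyacetophenone) and aldehyde A2 (3-benzyloxy-2,4,5-trimethoxybenzaldehyde) would be condensed to chalcone A3, cyclised oxidatively to the benzyl-protected flavone A4, and hydrogenolysed.
- The run-up to A1 would be weak: formylation, Baeyer–Villiger oxidation and a hot Lewis-acid Fries acylation would be spent in a long linear sequence on adding one oxygen and one acetyl group to a benzene ring.
- The making of A2 would be weak: demethylation, benzylation, oxidation of CHO to OH, re-formylation and methylation would form a single C–C bond in five protecting-group and redox steps.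
- The oxidative cyclisation of A3 would be weak: ring C would be closed at the wrong oxidation level and corrected afterwards with iodine in hot DMSO, where the HI set free endangers the 5-methoxy group peri to the carbonyl. The aldol step before it would need days of concentrated KOH on a hindered ketone.

**Retrosynthetic overview of the new route**

- Ring C is cut at three bonds at once: C4a–C4, C8a–O1 and O1–C2. C4a and C8a are the only two carbons of ring A without a methoxy group, and they are neighbours, so ring A is read as the symmetric 3,4,5,6-tetramethoxybenzyne. The other partner is a 3-arylpropiolic acid that brings C2, C3, C4, both oxygens of ring C and ring B.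
- Rings A and B are bought as benzene rings. Ring C is the only ring formed, in the same operation that first joins the two halves, and it is formed directly at the flavone oxidation level.
- The aryne precursor takes three steps from 1,2,3,4-tetramethoxybenzene, with no formylation and no Fries acylation. The acid takes four steps from 1,2,4-trimethoxybenzene, with no aldehyde and no benzyl shuttle. There is no chalcone, no dehydrogenation and no hydrogenolysis.

Key step: step 8

Assumption: 1,2,3,4-tetramethoxybenzene, 1,2,4-trimethoxybenzene and propiolic acid are taken as commercial; in the key step the arylpropiolic acid is the limiting component.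

**Ring A: aryne precursor**

Step 1
Reactants: 1 1,2,3,4-tetramethoxybenzene
Product: 4 2,3,4,5-tetramethoxyphenol, via aryllithium 2 (not isolated), via dimethyl arylboronate 3 (not isolated)
Conditions: n-BuLi (1.2 equiv), TMEDA, THF, 0 °C → rt; B(OMe)3, −78 °C → rt; AcOH, 30% H2O2, 0 °C → rt; aq Na2SO3
Reagents that add atoms: n-butyllithium, [Li]CCCC (lithium of 2); trimethyl borate, COB(OC)OC (boron of 3); hydrogen peroxide, OO (phenol oxygen of 4)
Why: Directed ortho-metalation, in which the two unsubstituted carbons of 1 are equivalent and each lies ortho to a methoxy group, so a single aryllithium should form, which is borylated and oxidised (C–B to C–O 1,2-shift) to the phenol.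

Step 2
Reactants: 4 2,3,4,5-tetramethoxyphenol
Product: 5 2-bromo-3,4,5,6-tetramethoxyphenol
Conditions: NBS (1.05 equiv), dry CH2Cl2, −20 → 0 °C, dark
Reagents that add atoms: N-bromosuccinimide, O=C1CCC(=O)N1Br
Why: Electrophilic aromatic bromination of a phenol at its only unsubstituted carbon, which is ortho to the hydroxyl; low temperature and exclusion of water should hold back oxidation to a quinone.

Step 3
Reactants: 5 2-bromo-3,4,5,6-tetramethoxyphenol
Product: 8 2,3,4,5-tetramethoxy-6-(trimethylsilyl)phenyl trifluoromethanesulfonate, via aryl silyl ether 6 (not isolated), via lithium silylphenoxide 7 (not isolated)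
Conditions: HMDS, THF, 70 °C, then evaporation; n-BuLi (1.1 equiv), THF, −100 → −78 °C; Tf2O (1.2 equiv), −78 °C → rt
Reagents that add atoms: hexamethyldisilazane, C[Si](C)(C)N[Si](C)(C)C; n-butyllithium, [Li]CCCC (lithium of 7); trifluoromethanesulfonic anhydride, O=S(=O)(OS(=O)(=O)C(F)(F)F)C(F)(F)F
Why: Standard three-stage route to an ortho-silylaryl triflate, by O-silylation, bromine–lithium exchange followed by a retro-Brook 1,3-silyl shift from oxygen to carbon, and O-triflation of the lithium phenoxide so released.

**Ring B: arylpropiolic acid**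

Step 4
Reactants: 9 1,2,4-trimethoxybenzene
Product: 12 2,3,6-trimethoxyphenol, via aryllithium 10 (not isolated), via dimethyl arylboronate 11 (not isolated)
Conditions: n-BuLi (1.1 equiv), THF, 0 °C → rt; B(OMe)3, −78 °C → rt; AcOH, 30% H2O2, 0 °C → rt; aq Na2SO3
Reagents that add atoms: n-butyllithium, [Li]CCCC (lithium of 10); trimethyl borate, COB(OC)OC (boron of 11); hydrogen peroxide, OO (phenol oxygen of 12)
Why: Directed ortho-metalation at C3 of 9, the only carbon flanked by two methoxy groups (cooperative 1,3-direction), then borylation and oxidation as in step 1; this oxygen becomes the free 3'-OH of the target.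

Step 5
Reactants: 12 2,3,6-trimethoxyphenol
Product: 13 2,3,6-trimethoxyphenyl pivalate
Conditions: PivCl (1.2 equiv), Et3N, DMAP (cat.), CH2Cl2, 0 °C → rt
Reagents that add atoms: pivaloyl chloride, CC(C)(C)C(Cl)=O
Why: DMAP-catalysed O-acylation masks the phenol as a hindered ester that should survive the later palladium and fluoride steps and that switches off the para-directing power of this oxygen.

Step 6
Reactants: 13 2,3,6-trimethoxyphenyl pivalate
Product: 14 3-iodo-2,5,6-trimethoxyphenyl pivalate
Conditions: NIS (1.1 equiv), TFA (cat.), MeCN, rt, dark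
Reagents that add atoms: N-iodosuccinimide, O=C1CCC(=O)N1I
Why: Electrophilic aromatic iodination, in which C5 of 13 is ortho to one methoxy group and para to another, whereas C4 is para to the pivaloyloxy group, which is twisted out of conjugation by its two ortho neighbours and inductively withdrawing, so iodine should enter at C5.

Step 7
Reactants: 14 3-iodo-2,5,6-trimethoxyphenyl pivalate; 15 propiolic acid
Product: 16 3-[3-(pivaloyloxy)-2,4,5-trimethoxyphenyl]prop-2-ynoic acid
Conditions: Pd(PPh3)4 (5 mol %), DBU (2.5 equiv), DMSO, 35 °C; then cold 1 M HCl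
Reagents that add atoms: none
Why: Copper-free Sonogashira coupling of an aryl iodide with propiolic acid, which should stop at the arylpropiolic acid because oxidative addition to the C–I bond is fast near room temperature while a decarboxylative second coupling needs a higher temperature.

**Union and completion**

Step 8
Reactants: 8 2,3,4,5-tetramethoxy-6-(trimethylsilyl)phenyl trifluoromethanesulfonate (1.5 equiv); 16 3-[3-(pivaloyloxy)-2,4,5-trimethoxyphenyl]prop-2-ynoic acid
Product: 19 2,3,6-trimethoxy-5-(5,6,7,8-tetramethoxy-4-oxo-4H-chromen-2-yl)phenyl pivalate, via tetramethoxybenzyne 17 (not isolated), via hydroxyaryl ynone 18 (not isolated)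
Conditions: CsF (4 equiv), dry THF, 125 °C, sealed tube, 24 h
Reagents that add atoms: none
Why: Fluoride strips the silyl group of 8 and expels triflate to give the symmetric aryne 17; the carboxylate of 16 adds through oxygen to one aryne carbon, the ortho aryl anion so formed attacks the ester carbonyl (1,3 O→C acyl shift, an anionic Fries-type rearrangement through a four-membered transition state), and the resulting 2-acylphenoxide 18 adds to the β-carbon of the ynone, the C3 carbanion taking up the proton that the acid brought in. The closest known reaction type is the formal insertion of arynes into the C–O bond of carboxylic acids under CsF in hot THF, which turns aroic acids into ortho-hydroxyaryl ketones and 3-arylpropiolic acids into flavones. Ring C is closed by intramolecular oxa-Michael addition in the 6-endo-dig mode, which should win over 5-exo-dig (aurone) closure because in an aprotic medium only the endo path gives a carbonyl-stabilised anion. No stereocenter is formed. Regioselectivity of the aryne addition is not an issue, because both aryne carbons are flanked by methoxy groups and are equivalent, so the oxygen and the acyl carbon can only end at C8a and C4a; the chemoselectivity needed is that the 3'-oxygen stays masked, which the pivalate hindered by two ortho methoxy groups should secure against fluoride and phenoxide. The flavone oxidation level is built in by the alkyne, so no dehydrogenation follows.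

Step 9
Reactants: 19 2,3,6-trimethoxy-5-(5,6,7,8-tetramethoxy-4-oxo-4H-chromen-2-yl)phenyl pivalate
Product: 20 Agehoustin C, 2-(3-hydroxy-2,4,5-trimethoxyphenyl)-5,6,7,8-tetramethoxy-4H-chromen-4-one
Conditions: K2CO3 (2 equiv), MeOH–THF, rt → 40 °C; then aq NH4Cl
Reagents that add atoms: none
Why: Base-catalysed transesterification (methanolysis) of the phenolic pivalate, whose phenoxide is a good leaving group; the flavone and the aryl methyl ethers should be inert to K2CO3 in methanol at this temperature.

**Compound list**

1 | 1,2,3,4-tetramethoxybenzene | COc1ccc(OC)c(OC)c1OC | starting material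
2 | (2,3,4,5-tetramethoxyphenyl)lithium | [Li]c1cc(OC)c(OC)c(OC)c1OC | intermediate (not isolated)
3 | dimethyl (2,3,4,5-tetramethoxyphenyl)boronate | COB(OC)c1cc(OC)c(OC)c(OC)c1OC | intermediate (not isolated)
4 | 2,3,4,5-tetramethoxyphenol | COc1cc(O)c(OC)c(OC)c1OC | intermediate
5 | 2-bromo-3,4,5,6-tetramethoxyphenol | COc1c(OC)c(OC)c(O)c(Br)c1OC | intermediate
6 | (2-bromo-3,4,5,6-tetramethoxyphenoxy)trimethylsilane | COc1c(OC)c(OC)c(O[Si](C)(C)C)c(Br)c1OC | intermediate (not isolated)
7 | lithium 2,3,4,5-tetramethoxy-6-(trimethylsilyl)phenoxide | [Li+].COc1c(OC)c(OC)c([O-])c([Si](C)(C)C)c1OC | intermediate (not isolated)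
8 | 2,3,4,5-tetramethoxy-6-(trimethylsilyl)phenyl trifluoromethanesulfonate | COc1c(OC)c(OC)c(OS(=O)(=O)C(F)(F)F)c([Si](C)(C)C)c1OC | intermediate
9 | 1,2,4-trimethoxybenzene | COc1ccc(OC)c(OC)c1 | starting material
10 | (2,3,6-trimethoxyphenyl)lithium | [Li]c1c(OC)ccc(OC)c1OC | intermediate (not isolated)
11 | dimethyl (2,3,6-trimethoxyphenyl)boronate | COB(OC)c1c(OC)ccc(OC)c1OC | intermediate (not isolated)
12 | 2,3,6-trimethoxyphenol | COc1ccc(OC)c(O)c1OC | intermediate
13 | 2,3,6-trimethoxyphenyl pivalate | COc1ccc(OC)c(OC(=O)C(C)(C)C)c1OC | intermediate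
14 | 3-iodo-2,5,6-trimethoxyphenyl pivalate | COc1cc(I)c(OC)c(OC(=O)C(C)(C)C)c1OC | intermediate
15 | propiolic acid (prop-2-ynoic acid) | C#CC(=O)O | starting material
16 | 3-[3-(pivaloyloxy)-2,4,5-trimethoxyphenyl]prop-2-ynoic acid | COc1cc(C#CC(=O)O)c(OC)c(OC(=O)C(C)(C)C)c1OC | intermediate
17 | 3,4,5,6-tetramethoxybenzyne | COC1=C(OC)C(OC)=C(OC)C#C1 | intermediate (not isolated)
18 | 1-(2-hydroxy-3,4,5,6-tetramethoxyphenyl)-3-[3-(pivaloyloxy)-2,4,5-trimethoxyphenyl]prop-2-yn-1-one (formed as its cesium phenoxide) | COc1cc(C#CC(=O)c2c(O)c(OC)c(OC)c(OC)c2OC)c(OC)c(OC(=O)C(C)(C)C)c1OC | intermediate (not isolated)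
19 | 2,3,6-trimethoxy-5-(5,6,7,8-tetramethoxy-4-oxo-4H-chromen-2-yl)phenyl pivalate | COc1cc(-c2cc(=O)c3c(OC)c(OC)c(OC)c(OC)c3o2)c(OC)c(OC(=O)C(C)(C)C)c1OC | intermediate
20 | Agehoustin C, 2-(3-hydroxy-2,4,5-trimethoxyphenyl)-5,6,7,8-tetramethoxy-4H-chromen-4-one (achiral) | COc1cc(-c2cc(=O)c3c(OC)c(OC)c(OC)c(OC)c3o2)c(OC)c(O)c1OC | target

**Step count and risks**

Total step count: 9. Longest linear sequence: 6 steps (steps 4, 5, 6, 7, 8, 9).

Steps most likely to fail:

1. Step 8 (aryne annulation). The ortho aryl anion may be protonated before the acyl shift, so that only the aryl ester forms; the propiolate may lose CO2 at 125 °C; or the ynone may close in the 5-exo mode. The fallback sets out from phenol 4 and acid 16 and comes back at 19, and it takes C4 from carbon monoxide instead of the carboxyl group. Phenol 4 would be iodinated at its only free carbon (NIS, CH2Cl2, 0 °C) to 2-iodo-3,4,5,6-tetramethoxyphenol F1. Acid 16 would be protodecarboxylated (CuCl cat., Et3N, MeCN, 60 °C) to 3-ethynyl-2,5,6-trimethoxyphenyl pivalate F2. F1, F2 and CO (1 atm) would then be joined by carbonylative Sonogashira annulation (PdCl2(PPh3)2, a divalent palladium precatalyst, Et2NH, DMF, 60 °C), the amine promoting 6-endo-dig closure of the ynone to 19.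

2. Step 6 (iodination). Site selectivity between C4 and C5 may be poor if the twisted inner methoxy group directs less strongly than expected. The fallback sets out from 9 and comes back at 14, and it fixes the position by a silicon placeholder. Compound 9 would be brominated (NBS, MeCN) to 1-bromo-2,4,5-trimethoxybenzene F3. Bromine–lithium exchange and silylation (n-BuLi, THF, −78 °C; TMSCl) would give trimethyl(2,4,5-trimethoxyphenyl)silane F4. Directed ortho-metalation between the two methoxy groups (the other free carbon is shielded by the silyl group), borylation and oxidation (n-BuLi; B(OMe)3; H2O2, AcOH) would give 2,3,6-trimethoxy-5-(trimethylsilyl)phenol F5. Pivaloylation (PivCl, Et3N, DMAP) would give 2,3,6-trimethoxy-5-(trimethylsilyl)phenyl pivalate F6, and ipso-iododesilylation (ICl, CH2Cl2, 0 °C) would put iodine exactly where silicon was, giving 14.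

3. Step 2 (bromination). The N-halo reagent may oxidise the electron-rich para-methoxyphenol to a quinone instead of brominating the ring. The fallback sets out from 4 and comes back at 8, bypassing 5 and the retro-Brook step. Phenol 4 would be carbamoylated (isopropyl isocyanate, Et3N cat., CH2Cl2) to 2,3,4,5-tetramethoxyphenyl N-isopropylcarbamate F7. In-situ N-silylation (TBSOTf, TMEDA), carbamate-directed ortho-lithiation at the only free carbon (n-BuLi, −78 °C) and TMSCl quench would give 2,3,4,5-tetramethoxy-6-(trimethylsilyl)phenyl N-isopropylcarbamate F8. Carbamate cleavage (DBU, Et2NH, MeCN, 40 °C) and triflation of the phenoxide in the same flask (PhNTf2) would give 8.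

Further compounds
F1 | step 8 | 2-iodo-3,4,5,6-tetramethoxyphenol | COc1c(OC)c(OC)c(O)c(I)c1OC
F2 | step 8 | 3-ethynyl-2,5,6-trimethoxyphenyl pivalate | COc1cc(C#C)c(OC)c(OC(=O)C(C)(C)C)c1OC
F3 | step 6 | 1-bromo-2,4,5-trimethoxybenzene | COc1cc(Br)c(OC)cc1OC
F4 | step 6 | trimethyl(2,4,5-trimethoxyphenyl)silane | COc1cc([Si](C)(C)C)c(OC)cc1OC
F5 | step 6 | 2,3,6-trimethoxy-5-(trimethylsilyl)phenol | COc1cc([Si](C)(C)C)c(OC)c(O)c1OC
F6 | step 6 | 2,3,6-trimethoxy-5-(trimethylsilyl)phenyl pivalate | COc1cc([Si](C)(C)C)c(OC)c(OC(=O)C(C)(C)C)c1OC
F7 | step 2 | 2,3,4,5-tetramethoxyphenyl N-isopropylcarbamate | COc1cc(OC(=O)NC(C)C)c(OC)c(OC)c1OC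
F8 | step 2 | 2,3,4,5-tetramethoxy-6-(trimethylsilyl)phenyl N-isopropylcarbamate | COc1c(OC)c(OC)c(OC(=O)NC(C)C)c([Si](C)(C)C)c1OC
A1 | direct plan | 1-(2-hydroxy-3,4,5,6-tetramethoxyphenyl)ethan-1-one | CC(=O)c1c(O)c(OC)c(OC)c(OC)c1OC
A2 | direct plan | 3-(benzyloxy)-2,4,5-trimethoxybenzaldehyde | COc1cc(C=O)c(OC)c(OCc2ccccc2)c1OC
A3 | direct plan | (E)-3-[3-(benzyloxy)-2,4,5-trimethoxyphenyl]-1-(2-hydroxy-3,4,5,6-tetramethoxyphenyl)prop-2-en-1-one | COc1cc(/C=C/C(=O)c2c(O)c(OC)c(OC)c(OC)c2OC)c(OC)c(OCc2ccccc2)c1OC
A4 | direct plan | 2-[3-(benzyloxy)-2,4,5-trimethoxyphenyl]-5,6,7,8-tetramethoxy-4H-chromen-4-one | COc1cc(-c2cc(=O)c3c(OC)c(OC)c(OC)c(OC)c3o2)c(OC)c(OCc2ccccc2)c1OC
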